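**Retrosynthetic overview**

1. The strategy rests on ring A of the cis-fused decalin: the gem-dimethyl carbon C4 lies between the carbinol C3 and the fusion methine C5, and C5 is γ to the oxygen-bearing C8 through C6–C7 of ring B.
2. Endgame disconnections: C8–CH3 (organocerium addition to a C8 ketone), the C6=C7 bond (conjugate reduction) and C9–C11 (enolate alkylation with homofarnesyl iodide) lead back to a cis-fused 3-hydroxy-6-en-8-one.
3. Key disconnection C4–C5: that enone comes from a ring B silyl dienol ether (C8(OSi)=C7–C6=C5) carrying an (S)-2,2-dimethyloxirane on a two-carbon tether from C10.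
4. The precursor comes from 3-methylcyclohexenone: asymmetric conjugate addition (sets C10), dehydrogenation, Shi epoxidation (sets C3), thermodynamic dienolate silylation.
5. Ring order: ring B is bought, ring A is closed onto it; the side chain comes from farnesol by one-carbon homologation.

Key step: step 5

Numbering: triterpenoid numbering is used (C3 carbinol, C4 gem-dimethyl, C5/C10 fusion, C8 tertiary carbinol, C9 chain-bearing, C11 first chain carbon); β is the face of the C10 methyl group. The target SMILES encodes H5, 3-OH, the C8 methyl and the C9 chain on the β face (cis A/B fusion) and 8-OH on the α face.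

Assumption: the sense of induction of the copper catalyst (step 1) and of the ketone catalyst (step 3) is taken from the usual models and would be confirmed by correlation on 4 and 6; the other catalyst enantiomer is available in each case.

**Route**

Step 1
Reactants: 1 3-methylcyclohex-2-en-1-one; 2 5-bromo-2-methylpent-2-ene
Product: 4 (3R)-3-methyl-3-(4-methylpent-3-en-1-yl)cyclohexan-1-one, via homoprenylmagnesium bromide 3 (not isolated)
Conditions: Mg, Et2O, 35 °C; then 1, Cu(OTf)2 (3 mol %), chiral C2-symmetric 1,3-diaryl-4,5-diphenylimidazolinium tetrafluoroborate (carbene precursor, 4 mol %), Et2O, 0 °C; aq NH4Cl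
Reagents that add atoms: none
Why: Copper-catalysed asymmetric conjugate addition of a Grignard reagent to a β-methyl cyclohexenone under N-heterocyclic carbene control is an established route to all-carbon quaternary centres; the ligand enantiomer is chosen so that the homoprenyl group adds to the face of C10 that gives (3R)-4, and the trisubstituted alkene is inert.

Step 2
Reactants: 4 (3R)-3-methyl-3-(4-methylpent-3-en-1-yl)cyclohexan-1-one
Product: 5 (5S)-5-methyl-5-(4-methylpent-3-en-1-yl)cyclohex-2-en-1-one
Conditions: IBX (1.5 equiv), DMSO–toluene, 70 °C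
Reagents that add atoms: none
Why: IBX dehydrogenation of a ketone through its enol: C10 carries no hydrogen, so the double bond can only form between C7 and C6, no dienone is possible, the isolated alkene is inert and C10 is untouched (its CIP letter changes from R to S only because the ring priorities change).

Step 3
Reactants: 5 (5S)-5-methyl-5-(4-methylpent-3-en-1-yl)cyclohex-2-en-1-one
Product: 6 (5S)-5-{2-[(2S)-3,3-dimethyloxiran-2-yl]ethyl}-5-methylcyclohex-2-en-1-one
Conditions: KHSO5 (Oxone, 1.4 equiv), fructose-derived ketone catalyst of the L series (30 mol %), K2CO3, Bu4NHSO4, Na2B4O7/Na2EDTA buffer, MeCN–CH2(OMe)2–H2O, 0 °C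
Reagents that add atoms: potassium peroxymonosulfate, [K+].[O-]S(=O)(=O)OO
Why: Shi epoxidation: the chiral dioxirane is electrophilic and oxidises the electron-rich trisubstituted alkene much faster than the conjugated C6=C7 bond, and the L-fructose-derived catalyst is expected to deliver oxygen to the alkene face that gives the (2S) oxirane, by catalyst control remote from C10.

Step 4
Reactants: 6 (5S)-5-{2-[(2S)-3,3-dimethyloxiran-2-yl]ethyl}-5-methylcyclohex-2-en-1-one
Product: 8 tert-butyl{[(5R)-5-{2-[(2S)-3,3-dimethyloxiran-2-yl]ethyl}-5-methylcyclohexa-1,3-dien-1-yl]oxy}dimethylsilane, via potassium dienolate 7 (not isolated)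
Conditions: KOt-Bu (1.3 equiv), THF, −78 to −20 °C (6 added slowly); then TBSCl (1.6 equiv), −78 to 0 °C; pentane, filtration through basic alumina
Reagents that add atoms: tert-butyldimethylsilyl chloride, CC(C)(C)[Si](C)(C)Cl
Why: Thermodynamic dienolate formation and O-silylation: with an alkoxide base and the t-BuOH it releases as proton shuttle, the α′ (C9) and γ (C5) enolates equilibrate to the more delocalised through-conjugated dienolate, which TBSCl traps on oxygen as the 1-silyloxy-1,3-diene, while the base-stable oxirane is spared the silyl triflate–amine conditions that would favour the cross-conjugated C9 isomer and attack the epoxide.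

Step 5
Reactants: 8 tert-butyl{[(5R)-5-{2-[(2S)-3,3-dimethyloxiran-2-yl]ethyl}-5-methylcyclohexa-1,3-dien-1-yl]oxy}dimethylsilane
Product: 9 (4aS,6S,8aR)-6-hydroxy-5,5,8a-trimethyl-4a,5,6,7,8,8a-hexahydronaphthalen-2(1H)-one (cis-fused 3β-hydroxy-4,4,10-trimethyl-6-en-8-one in target numbering)
Conditions: MeAlCl2 (1.5 equiv), CH2Cl2 (5 mM), −78 °C; aq NaHCO3, Rochelle salt
Reagents that add atoms: none
Why: Proposed new method: MeAlCl2 binds the oxirane oxygen and polarises the C4–O bond, the γ-carbon C5 of the O-silyl dienolate (C8(OSi)=C7–C6=C5) attacks the tertiary carbon C4 anti to the departing oxygen, and the silyloxy-allyl cation so formed loses its silyl group to chloride to leave the C8 ketone conjugated with C6=C7; the closest known reaction types are Lewis acid epoxy-olefin cyclisations terminated by silyl enol ethers and γ-selective vinylogous Mukaiyama alkylations by tertiary cation precursors, which have not been shown with an epoxide and a silyl dienol ether together. Ring A closes in the 6-endo mode at the epoxide (both oxirane carbons inside the new ring, opening at the tertiary carbon) and 6-exo with respect to the C5=C6 bond. The new stereocentre C5 is controlled by C10: the two-carbon tether can bring C4 onto the adjacent C5 only on the diene face that carries C1, so H5 ends on the face of the C10 methyl group and the fusion is cis. C3 keeps its oxirane configuration, and with the (S) epoxide the C3–O bond lies equatorial in the chair transition state (C10 methyl axial, C5–C6 bond axial), so epoxide and C10 are matched for anti opening. The step needs γ- over α-attack, which ring size secures because bonding of C7 to C4 would need a bridged eight-membered ring, and 6-endo over 5-exo opening, which the cation-stabilising tertiary C4 secures; Meinwald rearrangement of the activated epoxide is held back by the low temperature and the intramolecular nucleophile.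

Step 6
Reactants: 9 (4aS,6S,8aR)-6-hydroxy-5,5,8a-trimethyl-4a,5,6,7,8,8a-hexahydronaphthalen-2(1H)-one
Product: 10 (4aS,6S,8aR)-6-[(tert-butyldimethylsilyl)oxy]-5,5,8a-trimethyl-4a,5,6,7,8,8a-hexahydronaphthalen-2(1H)-one
Conditions: TBSOTf (1.3 equiv), 2,6-lutidine (2 equiv), CH2Cl2, −78 to −20 °C
Reagents that add atoms: tert-butyldimethylsilyl triflate, CC(C)(C)[Si](C)(C)OS(=O)(=O)C(F)(F)F
Why: Silyl triflate silylation of a hindered secondary alcohol next to a quaternary carbon; lutidine is too weak a base to enolise the enone at low temperature, and the ether protects O3 from the strong bases and organometallic reagents of steps 11 to 13.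

Step 7
Reactants: 11 (2E,6E)-farnesol
Product: 12 (2E,6E)-farnesal
Conditions: MnO2 (15 equiv), hexanes, rt
Reagents that add atoms: none
Why: MnO2 oxidises allylic alcohols selectively and should leave the (2E) geometry and the remote alkenes unchanged.

Step 8
Reactants: 12 (2E,6E)-farnesal
Product: 13 (3E,7E)-4,8,12-trimethyltrideca-1,3,7,11-tetraene
Conditions: Ph3PCH3Br, KOt-Bu, THF, 0 °C; then 12, 0 °C to rt
Reagents that add atoms: methyltriphenylphosphonium bromide, C[P+](c1ccccc1)(c1ccccc1)c1ccccc1.[Br-]
Why: Wittig methylenation of the enal by the non-stabilised ylide adds the terminal CH2 without touching the existing (E) alkenes.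

Step 9
Reactants: 13 (3E,7E)-4,8,12-trimethyltrideca-1,3,7,11-tetraene
Product: 15 (3E,7E)-4,8,12-trimethyltrideca-3,7,11-trien-1-ol (homofarnesol), via homofarnesyl(disiamyl)borane 14 (not isolated)
Conditions: disiamylborane (from BH3·SMe2 and 2-methylbut-2-ene), THF, 0 °C; then NaOH, H2O2, 0 °C to rt
Reagents that add atoms: hydrogen peroxide, OO
Why: Hydroboration–oxidation with a bulky dialkylborane: boron adds only to the terminal carbon of the monosubstituted alkene (anti-Markovnikov), the three trisubstituted alkenes are too hindered to react, and oxidation gives the primary homoallylic alcohol with the (3E,7E) geometry intact.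

Step 10
Reactants: 15 (3E,7E)-4,8,12-trimethyltrideca-3,7,11-trien-1-ol
Product: 16 (6E,10E)-13-iodo-2,6,10-trimethyltrideca-2,6,10-triene (homofarnesyl iodide)
Conditions: PPh3, imidazole, I2, CH2Cl2, 0 °C to rt
Reagents that add atoms: iodine, II
Why: Appel-type iodination converts the primary alcohol into the iodide by SN2 displacement of the oxyphosphonium group under conditions too mild to move the alkenes.

Step 11
Reactants: 10 (4aS,6S,8aR)-6-[(tert-butyldimethylsilyl)oxy]-5,5,8a-trimethyl-4a,5,6,7,8,8a-hexahydronaphthalen-2(1H)-one; 16 (6E,10E)-13-iodo-2,6,10-trimethyltrideca-2,6,10-triene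
Product: 18 (1R,4aS,6S,8aS)-6-[(tert-butyldimethylsilyl)oxy]-5,5,8a-trimethyl-1-[(3E,7E)-4,8,12-trimethyltrideca-3,7,11-trien-1-yl]-4a,5,6,7,8,8a-hexahydronaphthalen-2(1H)-one (9β chain), via lithium dienolate 17 (not isolated)
Conditions: LiN(i-Pr)2 (1.05 equiv), THF, −78 °C; HMPA (3 equiv), then 16 (1.5 equiv), −78 to −20 °C
Reagents that add atoms: none
Why: Kinetic deprotonation of the enone can occur only at C9 (α′; C5 is a hindered methine), giving the cross-conjugated lithium dienolate, whose C-alkylation by the primary iodide should take place on the convex β face, axially and anti to C1, which is pseudo-axial on ring B at C10, so that the chain ends cis to the C10 methyl group.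

Step 12
Reactants: 18 the 9β-alkylated enone
Product: 19 (1R,4aS,6S,8aS)-6-[(tert-butyldimethylsilyl)oxy]-5,5,8a-trimethyl-1-[(3E,7E)-4,8,12-trimethyltrideca-3,7,11-trien-1-yl]octahydronaphthalen-2(1H)-one
Conditions: [(Ph3P)CuH]6 (0.4 equiv), H2O (5 equiv), degassed THF, rt
Reagents that add atoms: none
Why: Conjugate hydride reduction of the enone by the phosphine-stabilised copper hydride; the isolated trisubstituted alkenes and the silyl ether are inert, and C9 is not enolised because the copper enolate forms toward C7.

Step 13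
Reactants: 19 the saturated C8 ketone
Product: 20 (1R,2R,4aS,6S,8aS)-6-[(tert-butyldimethylsilyl)oxy]-2,5,5,8a-tetramethyl-1-[(3E,7E)-4,8,12-trimethyltrideca-3,7,11-trien-1-yl]decahydronaphthalen-2-ol
Conditions: MeLi, CeCl3 (dried), THF, −78 °C, 1 h; then 19, −78 °C; aq NH4Cl
Reagents that add atoms: methyllithium, [Li]C
Why: 1,2-Addition of a weakly basic organocerium reagent to a hindered, enolisable ketone; in the ring B chair that keeps the quaternary C4 equatorial, C1 is axial and 1,3-syn to the α axial approach to C8, so methyl should enter equatorially from the convex β face and give the 8β-methyl 8α-carbinol.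

Step 14
Reactants: 20 the 3-O-silyl diol
Product: 21 (1R,2R,4aS,6S,8aS)-2,5,5,8a-tetramethyl-1-[(3E,7E)-4,8,12-trimethyltrideca-3,7,11-trien-1-yl]decahydronaphthalene-2,6-diol (IN0670)
Conditions: Bu4NF (3 equiv), THF, 50 °C
Reagents that add atoms: none
Why: Fluoride-mediated cleavage of the silyl ether; the tertiary carbinol, the stereocentres and the alkenes are untouched under these basic, non-ionising conditions.

**Compound list**

1 | 3-methylcyclohex-2-en-1-one | CC1=CC(=O)CCC1 | starting material
2 | 5-bromo-2-methylpent-2-ene | CC(C)=CCCBr | starting material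
3 | (4-methylpent-3-en-1-yl)magnesium bromide | CC(C)=CCC[Mg]Br | intermediate (not isolated)
4 | (3R)-3-methyl-3-(4-methylpent-3-en-1-yl)cyclohexan-1-one | CC(C)=CCC[C@]1(C)CC(=O)CCC1 | intermediate
5 | (5S)-5-methyl-5-(4-methylpent-3-en-1-yl)cyclohex-2-en-1-one | CC(C)=CCC[C@]1(C)CC(=O)C=CC1 | intermediate
6 | (5S)-5-{2-[(2S)-3,3-dimethyloxiran-2-yl]ethyl}-5-methylcyclohex-2-en-1-one | CC1(C)O[C@H]1CC[C@]1(C)CC(=O)C=CC1 | intermediate
7 | potassium (5R)-5-{2-[(2S)-3,3-dimethyloxiran-2-yl]ethyl}-5-methylcyclohexa-1,3-dien-1-olate | CC1(C)O[C@H]1CC[C@]1(C)CC([O-])=CC=C1.[K+] | intermediate (not isolated)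
8 | tert-butyl{[(5R)-5-{2-[(2S)-3,3-dimethyloxiran-2-yl]ethyl}-5-methylcyclohexa-1,3-dien-1-yl]oxy}dimethylsilane | CC1(C)O[C@H]1CC[C@]1(C)CC(O[Si](C)(C)C(C)(C)C)=CC=C1 | intermediate
9 | (4aS,6S,8aR)-6-hydroxy-5,5,8a-trimethyl-4a,5,6,7,8,8a-hexahydronaphthalen-2(1H)-one | C1[C@@]2(C)CC[C@H](O)C(C)(C)[C@H]2C=CC1=O | intermediate
10 | (4aS,6S,8aR)-6-[(tert-butyldimethylsilyl)oxy]-5,5,8a-trimethyl-4a,5,6,7,8,8a-hexahydronaphthalen-2(1H)-one | C1[C@@]2(C)CC[C@H](O[Si](C)(C)C(C)(C)C)C(C)(C)[C@H]2C=CC1=O | intermediate
11 | (2E,6E)-farnesol | CC(C)=CCC/C(C)=C/CC/C(C)=C/CO | starting material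
12 | (2E,6E)-farnesal | CC(C)=CCC/C(C)=C/CC/C(C)=C/C=O | intermediate
13 | (3E,7E)-4,8,12-trimethyltrideca-1,3,7,11-tetraene | CC(C)=CCC/C(C)=C/CC/C(C)=C/C=C | intermediate
14 | bis(3-methylbutan-2-yl)[(3E,7E)-4,8,12-trimethyltrideca-3,7,11-trien-1-yl]borane | CC(C)=CCC/C(C)=C/CC/C(C)=C/CCB(C(C)C(C)C)C(C)C(C)C | intermediate (not isolated)
15 | (3E,7E)-4,8,12-trimethyltrideca-3,7,11-trien-1-ol | CC(C)=CCC/C(C)=C/CC/C(C)=C/CCO | intermediate
16 | (6E,10E)-13-iodo-2,6,10-trimethyltrideca-2,6,10-triene | CC(C)=CCC/C(C)=C/CC/C(C)=C/CCI | intermediate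
17 | lithium cross-conjugated dienolate of 10 (C9=C8–O−, C6=C7) | [Li+].[O-]C1=C[C@@]2(C)CC[C@H](O[Si](C)(C)C(C)(C)C)C(C)(C)[C@H]2C=C1 | intermediate (not isolated)
18 | (1R,4aS,6S,8aS)-6-[(tert-butyldimethylsilyl)oxy]-5,5,8a-trimethyl-1-[(3E,7E)-4,8,12-trimethyltrideca-3,7,11-trien-1-yl]-4a,5,6,7,8,8a-hexahydronaphthalen-2(1H)-one | CC(C)=CCC/C(C)=C/CC/C(C)=C/CC[C@@H]1[C@@]2(C)CC[C@H](O[Si](C)(C)C(C)(C)C)C(C)(C)[C@H]2C=CC1=O | intermediate
19 | (1R,4aS,6S,8aS)-6-[(tert-butyldimethylsilyl)oxy]-5,5,8a-trimethyl-1-[(3E,7E)-4,8,12-trimethyltrideca-3,7,11-trien-1-yl]octahydronaphthalen-2(1H)-one | CC(C)=CCC/C(C)=C/CC/C(C)=C/CC[C@@H]1[C@@]2(C)CC[C@H](O[Si](C)(C)C(C)(C)C)C(C)(C)[C@H]2CCC1=O | intermediate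
20 | (1R,2R,4aS,6S,8aS)-6-[(tert-butyldimethylsilyl)oxy]-2,5,5,8a-tetramethyl-1-[(3E,7E)-4,8,12-trimethyltrideca-3,7,11-trien-1-yl]decahydronaphthalen-2-ol | CC(C)=CCC/C(C)=C/CC/C(C)=C/CC[C@@H]1[C@@]2(C)CC[C@H](O[Si](C)(C)C(C)(C)C)C(C)(C)[C@H]2CC[C@@]1(C)O | intermediate
21 | (1R,2R,4aS,6S,8aS)-2,5,5,8a-tetramethyl-1-[(3E,7E)-4,8,12-trimethyltrideca-3,7,11-trien-1-yl]decahydronaphthalene-2,6-diol (IN0670) | CC(C)=CCC/C(C)=C/CC/C(C)=C/CC[C@@H]1[C@@]2(C)CC[C@H](O)C(C)(C)[C@H]2CC[C@@]1(C)O | target

**Step count**

Total step count: 14. Longest linear sequence: 10 steps (steps 1–6 and 11–14, from 1 and 2); the side-chain branch (steps 7–10) joins at step 11.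

**Steps most likely to fail**

1. Step 5 (proposed new method). The activated epoxide may rearrange by hydride shift, or the dienol ether may lose its silyl group before the C4–C5 bond forms, so that ring A does not close. The precursor also depends on γ- rather than α′-enolisation in step 4.
 Fallback (known chemistry; sets out from 1 and 2, returns at 9): the C4–C5 bond is made in the established, non-vinylogous way, by a Lewis acid epoxide opening terminated by a simple silyl enol ether carbon, and the enone is transposed afterwards. This path does not pass through 8, so it also holds if step 4 gives the cross-conjugated isomer. Step 1 run with the enantiomeric ligand would give (3S)-3-methyl-3-(4-methylpent-3-en-1-yl)cyclohexan-1-one F1. IBX as in step 2 would give (5R)-5-methyl-5-(4-methylpent-3-en-1-yl)cyclohex-2-en-1-one F2. The epoxidation of step 3 would give (5R)-5-{2-[(2S)-3,3-dimethyloxiran-2-yl]ethyl}-5-methylcyclohex-2-en-1-one F3, in which the carbonyl carbon is C6 and the CH2 between it and the quaternary carbon is C5. Kinetic deprotonation (LiN(i-Pr)2, THF, −78 °C; TBSCl, HMPA) removes that α′ hydrogen, the only one an amide base takes, and should give the cross-conjugated tert-butyl{[(3R)-3-{2-[(2S)-3,3-dimethyloxiran-2-yl]ethyl}-3-methylcyclohexa-1,5-dien-1-yl]oxy}dimethylsilane F4 with no regiochemical question. MeAlCl2 in CH2Cl2 at −78 °C should then close ring A through C5 onto C4, cis for the same tether reason, to (4aR,7S,8aS)-7-hydroxy-4a,8,8-trimethyl-4a,5,6,7,8,8a-hexahydronaphthalen-1(4H)-one F5. Wharton transposition follows: H2O2/NaOH at 0 °C to the 7,8-epoxy 6-ketone F6, then N2H4·H2O/AcOH to the 6-en-8-ol F7. MnO2 oxidation of the allylic alcohol would give 9. The epoxidation is kept cold and brief because H5 is then α to a carbonyl group.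

2. Step 11. C–C bond formation at C9, next to the quaternary C10, may be slow, and the hindered enolate may instead dehydroiodinate the homoallylic iodide (E2) and return 10. Proton exchange between product and enolate could also erode the C9 configuration.
 Fallback (sets out from 10, returns at 18): the ketone is alkylated as its azaenolate, which is more nucleophilic and less prone to act as a base toward the iodide. Me2NNH2 (AcOH cat., EtOH, 60 °C) would convert 10 into its N,N-dimethylhydrazone F8. LiN(i-Pr)2 (THF, 0 °C) and then 16 (−78 to 0 °C) should give the C9-alkylated hydrazone F9 with the same axial, β-face preference. CuCl2 in aqueous THF at pH 7 would release 18.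

3. Step 13. The β-face approach passes the axial C9 chain, so facial selectivity may be poor or reversed, and the hindered ketone may be enolised in place of addition.
 Fallback (sets out from 19, returns at 20): the methyl group is brought in as a methylene under thermodynamic control. Dimethylsulfoxonium methylide (Me3S(O)I, NaH, DMSO–THF, rt; Corey–Chaykovsky reaction) adds reversibly and should give the spiro-oxirane F10 with the new C–C bond equatorial (β) and the oxygen axial (α). LiBHEt3 (THF, 0 °C) opens the oxirane at CH2 and gives 20.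

**Further compounds**

F1 | step 5 | (3S)-3-methyl-3-(4-methylpent-3-en-1-yl)cyclohexan-1-one | CC(C)=CCC[C@@]1(C)CC(=O)CCC1
F2 | step 5 | (5R)-5-methyl-5-(4-methylpent-3-en-1-yl)cyclohex-2-en-1-one | CC(C)=CCC[C@@]1(C)CC(=O)C=CC1
F3 | step 5 | (5R)-5-{2-[(2S)-3,3-dimethyloxiran-2-yl]ethyl}-5-methylcyclohex-2-en-1-one | CC1(C)O[C@H]1CC[C@@]1(C)CC(=O)C=CC1
F4 | step 5 | tert-butyl{[(3R)-3-{2-[(2S)-3,3-dimethyloxiran-2-yl]ethyl}-3-methylcyclohexa-1,5-dien-1-yl]oxy}dimethylsilane | CC1(C)O[C@H]1CC[C@@]1(C)C=C(O[Si](C)(C)C(C)(C)C)C=CC1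
F5 | step 5 | (4aR,7S,8aS)-7-hydroxy-4a,8,8-trimethyl-4a,5,6,7,8,8a-hexahydronaphthalen-1(4H)-one | C1[C@@]2(C)CC[C@H](O)C(C)(C)[C@H]2C(=O)C=C1
F6 | step 5 | 7,8-epoxide of F5 (target numbering; oxirane configuration not fixed) | C1[C@@]2(C)CC[C@H](O)C(C)(C)[C@H]2C(=O)C2OC12
F7 | step 5 | cis-fused 4,4,10-trimethyl-6-ene-3β,8-diol (target numbering; C8 configuration not fixed) | C1[C@@]2(C)CC[C@H](O)C(C)(C)[C@H]2C=CC1O
F8 | step 11 | N,N-dimethylhydrazone of 10 | C1[C@@]2(C)CC[C@H](O[Si](C)(C)C(C)(C)C)C(C)(C)[C@H]2C=CC1=NN(C)C
F9 | step 11 | N,N-dimethylhydrazone of 18 | CC(C)=CCC/C(C)=C/CC/C(C)=C/CC[C@@H]1[C@@]2(C)CC[C@H](O[Si](C)(C)C(C)(C)C)C(C)(C)[C@H]2C=CC1=NN(C)C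
F10 | step 13 | C8 spiro-oxirane of 19 (CH2 on the β face, oxygen on the α face) | CC(C)=CCC/C(C)=C/CC/C(C)=C/CC[C@@H]1[C@@]2(C)CC[C@H](O[Si](C)(C)C(C)(C)C)C(C)(C)[C@H]2CC[C@]13CO3
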